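Eudesmane numbering is used throughout: ring A is C1–C5/C10, ring B is C5–C10, C14 is the methyl on C10, C15 the methyl on C4, and C11–C13 the hydroxy‑isopropyl group on C7.

## Analysis of the target

The target is a trans‑fused eudesmane (5α‑H, 10β‑methyl) whose C3 hydroxyl is esterified with (2S,3S)‑2,3‑epoxy‑2‑methylbutanoic acid. The decalin carries five stereocentres (3R,4S,5R,7S,10R) and the epoxide two more (2′S,3′S). C4 holds an equatorial α‑hydroxyl and an axial β‑methyl that is 1,3‑diaxial to C14; the C3 oxygen is α (axial) and cis to the C4 hydroxyl. C7 carries an α‑hydroxyl and, on the β side, the C11 carbinol, next to the C8 ketone. The sensitive parts are the glycidic ester (acid, nucleophiles), the tertiary α‑ketol at C7/C8, and the C11 carbinol, which is β to the C8 ketone and can be lost as acetone by retro‑aldol cleavage under base. The difficulty lies in three fully substituted carbons (C4, C7, C10), two of them oxygenated, in two ketone‑level carbons (C4 and C8) that must be told apart, and in the dense oxygenation of a small skeleton. The strategy rests on ring B: C7, C8 and C10 carry the carbinol, the oxygen and the methyl of 2‑(2‑hydroxypropan‑2‑yl)‑5‑methylphenol. Hydroxylation of that phenol at C7 gives the tertiary ketol and the C8 ketone together and makes C10 the β‑carbon of an enone. A C1 radical on a four‑carbon chain at C5 can then close ring A onto C10.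

## Retrosynthetic reasoning

**C3 ester.** The acyl–oxygen bond of 22 is cut first, giving tetraol 16 and epoxy acid 20. The glycidic ester is the most fragile group and should see no other step. In 16 the C3 hydroxyl is the only secondary one, so the forward reaction only has to acylate it beside three tertiary hydroxyls.

**Epoxy acid.** Acid 20 goes back to epoxy alcohol 19 (oxidation level) and then to (Z)‑allylic alcohol 18 (both epoxide C–O bonds), which comes from angelic acid 17. Cutting at the epoxide lets a tartrate‑controlled epoxidation set both centres, and the Z geometry of 17 supplies the relative configuration.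

**7,11‑Diol.** Tetraol 16 comes from acetonide 15. The five‑membered ketal keeps the diol from retro‑aldol cleavage during the basic and radical steps, and it is taken off before the ester is introduced.

**C3 and C4.** In 15 the C4–O bond is cut (hydration of C4=C15 in allylic alcohol 14), then the C3–O bond (allylic oxidation of alkene 13), then C4=C15 (methylenation of diketone 12). All three operations grow out of the one carbonyl that the ring closure leaves at C4, and the axial C14 methyl is the control element for C3 and C4. The forward reactions must distinguish the C4 ketone from the crowded C8 ketone.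

**C5.** Diketone 12 comes from enedione 11 by adding hydrogen to C5=C6, and 11 from its C4 dioxolane 10. C5 is α to the C4 ketone, so the ring fusion can be corrected by equilibration at this point and nowhere later.

**C1–C10 (key disconnection).** In 10 the C1–C10 bond is cut, giving iodide 9. Cutting here leaves ring B untouched with every substituent already on it, and it forms the quaternary carbon by a radical addition to an sp2 carbon, which tolerates crowding. C5 stays trigonal, so only C10 is set, under the control of the spiro carbon C7. Compound 9 carries C4 as a dioxolane and not as a free ketone. With a free C4 carbonyl, C5=C6 would be a second enone whose carbonyl lies inside the tether, and closure onto its β‑carbon C6 in the 6‑endo mode would be the expected outcome.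

**Ortho‑quinol.** Iodide 9 comes from chloride 8 (halide exchange), 8 from diol 7 (ketal C–O bonds), and 7 from phenol 6 by cutting the C7–O bond. That is the dearomatising hydroxylation, which has to be regioselective for the carbinol‑bearing ortho carbon and enantioselective.

**Arene.** Phenol 6 is cut at the two C11–methyl bonds to ester 4 and methylmagnesium bromide 5. Ketal 4 comes from ketone 3, and 3 is cut at C4–C5 (Friedel–Crafts acylation) to methyl 4‑methylsalicylate 1 and 4‑chlorobutanoyl chloride 2. The phenol and the methyl group both direct the acyl group to the carbon that becomes C5.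

## Alternatives that were turned down

**Alternative 1:** The decalin is cut at C1–C2 and C5–C10. The open‑chain trienone A2 would close both rings in one intramolecular Diels–Alder reaction: activated by Et2AlCl, the C1=C10 bond of its isopropenyl ketone adds across the C2=C3–C4=C5 diene to give A1, 11‑(triethylsilyloxy)eudesm‑3‑en‑9‑one.
- For it: two C–C bonds, both rings and the C5/C10 pair arise in one step, and the absolute configuration comes from a chiral‑pool monoterpene. A1 also holds a C3=C4 alkene with C15 in place, which a cis‑dihydroxylation on the α face would turn into the 3α,4α‑diol in one step. On C3/C4 this is stronger than the chosen route, which needs three steps there and relies on a radical trapping for C4.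
- Against it: the ketone of A1 is at C9, not C8. It has to be transposed, and the C7 hydroxyl then has to be put on a carbon that already bears the protected carbinol, which is a long late sequence on ring B ending in a tertiary stereocentre. The ring‑fusion outcome with a dienophile that carries the angular methyl is also not assured.
- Comparison: the chosen strategy gives up the short C3/C4 solution but starts with C7–O, C8=O, C11 and C14 in their final places.

**Alternative 2:** Ring B is cut at C7–C8. Keto aldehyde A4 has ring A already formed, the C8 aldehyde on the C10 arm and the C7 isopropenyl ketone on the C5 arm. A triazolium‑derived N‑heterocyclic carbene would turn the aldehyde into an acyl anion equivalent that adds to the ketone carbonyl, closing ring B to A3, 7α‑hydroxyeudesma‑3,11‑dien‑8‑one.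
- For it: the key step creates the tertiary ketol C7(OH)–C8(=O) of the target directly and catalytically. The two alkenes of A3 map onto the remaining oxygens (C3=C4 to the diol, C11=C12 to the carbinol), so the end game is shorter and arguably safer than the chosen one. On that point this alternative is stronger.
- Against it: A4 contains the quaternary C10 and the C5 stereocentre with two different functionalised arms, and making it as one enantiomer is a multistep task that the key step does nothing for. The acyl anion must also prefer 1,2‑addition to a hindered ketone over conjugate addition and aldehyde self‑condensation, and the C7 configuration rests on catalyst–substrate matching.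
- Comparison: the chosen strategy makes the same ketol by oxidising an aromatic carbon before any ring fusion exists and reaches its key‑step precursor in six steps. The price is a less certain key step.

**Alternative 3:** The decalin is cut at C4–C5 and C9–C10. The achiral enyne enol silane A6 would be treated with cationic monovalent gold from (DTBM-MeO-BIPHEP)(AuCl)2 of the appropriate handedness and AgSbF6. The alkyne is activated, C5 attacks C4, and C9 of the enol silane traps the C10 cation, giving A5, 4(15)‑methylene‑11,12,13‑trinoreudesman‑8‑one (5α‑H, 10β‑methyl).
- For it: both rings and both ring‑fusion centres come from an achiral chain in one catalytic enantioselective step. The trans fusion follows from anti addition across the E alkene, which is better secured mechanistically than the ring fusion of the chosen route, and C4=C15 is already present. A catalytic source of chirality is at least as good as the stoichiometric chiral iodane used here.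
- Against it: A5 has neither carbon nor oxygen at C7. The three‑carbon carbinol and the C7 hydroxyl would have to be added to a plain ketone by an aldol reaction and an α‑hydroxylation of a retro‑aldol‑prone β‑hydroxy ketone, setting a tertiary centre by substrate control. The enantioselectivity for this substrate class is uncertain as well.
- Comparison: the chosen strategy carries the difficult ring B pattern from the first step and spends no step on C7 or C11 after the ring closure.

Key step: step 7

Assumption: the sense of induction of the axially chiral iodane on this phenol cannot be predicted with confidence; the atropisomer that gives (S) at C7 is meant, and (S)‑7 is drawn throughout.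

Assumption: methyl 4‑methylsalicylate (1) is bought as such; it is also one esterification away from 4‑methylsalicylic acid.

## Steps

Step 1
Reactants: 1 methyl 2-hydroxy-4-methylbenzoate (methyl 4-methylsalicylate); 2 4-chlorobutanoyl chloride
Product: 3 methyl 5-(4-chlorobutanoyl)-2-hydroxy-4-methylbenzoate
Conditions: AlCl3 (3 equiv), 1,2-dichloroethane, 0 °C to 40 °C; aq. HCl work-up
Reagents that add atoms: none
Why: Friedel–Crafts acylation; the hydroxyl (para) and the methyl group (ortho) both direct to the carbon that becomes C5, the other free position ortho to the hydroxyl is flanked on both sides, and the primary chloride does not react under these conditions.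

Step 2
Reactants: 3 methyl 5-(4-chlorobutanoyl)-2-hydroxy-4-methylbenzoate
Product: 4 methyl 5-[2-(3-chloropropyl)-1,3-dioxolan-2-yl]-2-hydroxy-4-methylbenzoate
Conditions: ethane-1,2-diol (5 equiv), p-TsOH (cat.), toluene, reflux, Dean–Stark trap; Et3N-buffered chromatography
Reagents that add atoms: ethane-1,2-diol, OCCO
Why: Acid-catalysed ketalisation with azeotropic removal of water masks the C4 ketone against the Grignard reagent and stays on through the ring closure; any ester exchange with the diol is harmless because all esters give the same carbinol in step 3.

Step 3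
Reactants: 4 methyl 5-[2-(3-chloropropyl)-1,3-dioxolan-2-yl]-2-hydroxy-4-methylbenzoate; 5 methylmagnesium bromide
Product: 6 4-[2-(3-chloropropyl)-1,3-dioxolan-2-yl]-2-(2-hydroxypropan-2-yl)-5-methylphenol
Conditions: MeMgBr (4 equiv), THF, 0 °C to rt; sat. aq. NH4Cl
Reagents that add atoms: none
Why: Double Grignard addition to the ester after deprotonation of the phenol builds the C11 carbinol; the ketal and the primary chloride are inert to the reagent at this temperature, and the neutral work-up avoids dehydration of the benzylic tertiary alcohol.

Step 4
Reactants: 6 4-[2-(3-chloropropyl)-1,3-dioxolan-2-yl]-2-(2-hydroxypropan-2-yl)-5-methylphenol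
Product: 7 (6S)-4-[2-(3-chloropropyl)-1,3-dioxolan-2-yl]-6-hydroxy-6-(2-hydroxypropan-2-yl)-3-methylcyclohexa-2,4-dien-1-one (ortho-quinol with 7α-hydroxyl)
Conditions: axially chiral bis(λ5-iodane) (pentavalent iodine; 1 equiv), CH2Cl2, −40 °C to 0 °C; aq. Na2S2O3/NaHCO3 work-up; crude product taken on at once
Reagents that add atoms: 2,2′-diiodyl-6,6′-dimethoxy-1,1′-biphenyl (single atropisomer), COc1cccc(I(=O)=O)c1-c1c(OC)cccc1I(=O)=O
Why: Hydroxylative phenol dearomatisation, as established for 2-alkylphenols of the thymol type: the phenol binds iodine and oxygen is passed to the ortho carbon in a [2,3]-type shift; the carbinol-bearing carbon C7 is favoured because the neighbouring hydroxyl can also bind iodine and the other ortho carbon is flanked by the methyl group, the chiral biaryl selects the face to give (S), and the substituents on C10 and C5 slow the [4+2] dimerisation of the dienone.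

Step 5
Reactants: 7 (6S)-4-[2-(3-chloropropyl)-1,3-dioxolan-2-yl]-6-hydroxy-6-(2-hydroxypropan-2-yl)-3-methylcyclohexa-2,4-dien-1-one
Product: 8 (5S)-9-[2-(3-chloropropyl)-1,3-dioxolan-2-yl]-2,2,4,4,8-pentamethyl-1,3-dioxaspiro[4.5]deca-7,9-dien-6-one (7α,11-acetonide)
Conditions: 2,2-dimethoxypropane (5 equiv), PPTS (cat.), CH2Cl2, rt
Reagents that add atoms: 2,2-dimethoxypropane, COC(C)(C)OC
Why: Acid-catalysed ketal exchange ties the two tertiary hydroxyls into a dioxolane, which blocks retro-aldol loss of acetone (rearomatisation to a catechol) and places only the small ring oxygen on the α face and the gem-dimethyl carbon C11 on the β face of the flat dienone; the C4 dioxolane is stable in the absence of water.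

Step 6
Reactants: 8 (5S)-9-[2-(3-chloropropyl)-1,3-dioxolan-2-yl]-2,2,4,4,8-pentamethyl-1,3-dioxaspiro[4.5]deca-7,9-dien-6-one
Product: 9 (5S)-9-[2-(3-iodopropyl)-1,3-dioxolan-2-yl]-2,2,4,4,8-pentamethyl-1,3-dioxaspiro[4.5]deca-7,9-dien-6-one
Conditions: NaI (5 equiv), NaHCO3 (trace), acetone, reflux, dark
Reagents that add atoms: sodium iodide, [Na+].[I-]
Why: Finkelstein exchange driven by precipitation of NaCl; the iodide is needed because the silyl radical abstracts iodine much faster than it adds to the dienone, and it is made only after the oxidation step, which an alkyl iodide would not survive.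

Step 7
Reactants: 9 (5S)-9-[2-(3-iodopropyl)-1,3-dioxolan-2-yl]-2,2,4,4,8-pentamethyl-1,3-dioxaspiro[4.5]deca-7,9-dien-6-one
Product: 10 4,4-ethylenedioxy-7α,11-isopropylidenedioxy-15-noreudesm-5-en-8-one (10β-methyl; 7S,10R)
Conditions: (Me3Si)3SiH (1.3 equiv, syringe pump), Et3B (0.3 equiv, portions), air (trace), toluene (0.005 M), rt
Reagents that add atoms: none
Why: Proposed new method: the closest known reaction type is the silane- or stannane-mediated 6-exo cyclisation of primary alkyl radicals onto the β-carbon of cyclohexenones and of 4,4-disubstituted cyclohexa-2,5-dienones, including closures that make quaternary carbons, which has not been shown on a 6,6-dioxygenated cyclohexa-2,4-dienone. Ethyl radicals from Et3B and O2 start a chain in which (Me3Si)3Si• takes iodine from C1, the nucleophilic primary radical adds to C10, the β-carbon of the C8 enone, and the resulting C9 radical, stabilised by the ketone, takes hydrogen from the silane. Ring A closes in the 6-exo-trig mode through a chair-like transition state while C5 stays trigonal, so no ring-fusion centre is set in this step. The only new stereocentre is C10: the dienone is flat, its β face is covered by the gem-dimethyl group of C11 on the spiro carbon C7 and its α face carries only O7, so C1 should bond on the α face and leave C14 β. The step also needs site selectivity, because C1 can reach C6, the δ-carbon of the dienone, in a 6-endo closure and C5 in a 5-exo closure. C4 is therefore kept as its dioxolane, which removes the second enone that would make C6 a β-carbon with the carbonyl inside the forming ring, the arrangement in which 6-endo closure is known to win; attack on C5 is a mismatched addition to the γ-carbon. What then favours C10 is the polar match of the nucleophilic radical with the enone β-carbon and the exo geometry, but the substrate does not enforce this, and it is the main risk of the route. Slow addition of the silane at high dilution gives the slow closure onto a fully substituted carbon time to compete with direct reduction of the radical.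

Step 8
Reactants: 10 4,4-ethylenedioxy-7α,11-isopropylidenedioxy-15-noreudesm-5-en-8-one
Product: 11 7α,11-isopropylidenedioxy-15-noreudesm-5-ene-4,8-dione (10β-methyl)
Conditions: PPTS (0.2 equiv), acetone/H2O (10:1), 45 °C
Reagents that add atoms: water, O
Why: Mild acid-catalysed hydrolysis of the allylic ketal, whose oxocarbenium ion is tertiary and allyl-stabilised; the crowded acetonide next to the C8 ketone hydrolyses far more slowly and is held in place by the acetone solvent.

Step 9
Reactants: 11 7α,11-isopropylidenedioxy-15-noreudesm-5-ene-4,8-dione
Product: 12 7α,11-isopropylidenedioxy-15-nor-5α-eudesmane-4,8-dione (trans-fused; 5R,7S,10R)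
Conditions: H2 (1 atm), 10% Pd/C, EtOAc, rt; then DBU (0.2 equiv), CH2Cl2, rt
Reagents that add atoms: none
Why: Heterogeneous hydrogenation of the enone takes place on the α face, since the β face carries both C14 and the C11 gem-dimethyl group, and gives 5α-H; C5 is α to the C4 ketone, so the base treatment moves any cis isomer to the trans-fused diketone, in which C11 is equatorial and only O7 is axial.

Step 10
Reactants: 12 7α,11-isopropylidenedioxy-15-nor-5α-eudesmane-4,8-dione
Product: 13 7α,11-isopropylidenedioxy-5α-eudesm-4(15)-en-8-one
Conditions: Ph3PCH3Br (2.5 equiv), KOtBu (2.3 equiv), toluene, 0 °C to 60 °C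
Reagents that add atoms: methyltriphenylphosphonium bromide (as its ylide), C[P+](c1ccccc1)(c1ccccc1)c1ccccc1.[Br-]
Why: Wittig methylenation; the C4 ketone lies between a CH2 and a CH group and is far more accessible than the C8 ketone, which sits between the fully substituted C7 and a neopentyl-type CH2, and the acetonide keeps the diol from retro-aldol cleavage by the basic ylide.

Step 11
Reactants: 13 7α,11-isopropylidenedioxy-5α-eudesm-4(15)-en-8-one
Product: 14 3α-hydroxy-7α,11-isopropylidenedioxy-5α-eudesm-4(15)-en-8-one
Conditions: SeO2 (0.5 equiv), t-BuOOH (2.5 equiv), CH2Cl2, rt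
Reagents that add atoms: selenium dioxide (oxygen carrier), O=[Se]=O; tert-butyl hydroperoxide (terminal oxidant), CC(C)(C)OO
Why: Allylic oxidation by ene reaction and [2,3]-sigmatropic shift; the C3 methylene reacts in preference to the C5 methine, and with exocyclic methylene groups on chair cyclohexanes the oxygen is delivered axially, here on the α face, which is free of the angular methyl.

Step 12
Reactants: 14 3α-hydroxy-7α,11-isopropylidenedioxy-5α-eudesm-4(15)-en-8-one
Product: 15 3α,4α-dihydroxy-7α,11-isopropylidenedioxy-5α-eudesman-8-one
Conditions: Mn(dpm)3 (10 mol%), PhSiH3 (2.5 equiv), O2 (1 atm), i-PrOH/CH2Cl2, 0 °C to rt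
Reagents that add atoms: dioxygen, O=O
Why: Mukaiyama hydration: hydrogen-atom transfer from a manganese hydride to C15 gives the tertiary C4 radical, which is trapped by O2 and reduced to the alcohol (Markovnikov); O2 should approach in the equatorial direction on the α face, because the axial approach on the β face is 1,3-diaxial to C14, which gives 4α-OH and 4β-methyl with the small free 3α-hydroxyl next door.

Step 13
Reactants: 15 3α,4α-dihydroxy-7α,11-isopropylidenedioxy-5α-eudesman-8-one
Product: 16 3α,4α,7α,11-tetrahydroxy-5α-eudesman-8-one
Conditions: CF3CO2H/H2O/THF (1:1:4), 0 °C to rt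
Reagents that add atoms: none
Why: Acid hydrolysis of the acetonide at the one stage where the molecule holds no alkene, epoxide or ester; the mildest acid that cleaves this crowded ketal is used so that the tertiary alcohols and the α-ketol are not disturbed.

Step 14
Reactants: 17 angelic acid ((Z)-2-methylbut-2-enoic acid)
Product: 18 (Z)-2-methylbut-2-en-1-ol
Conditions: LiAlH4 (1.2 equiv), Et2O, 0 °C to rt
Reagents that add atoms: none
Why: Hydride reduction of the acid to the allylic alcohol; alkyl-substituted acrylic acids are reduced at the carboxyl group without touching the alkene, and the Z geometry is kept.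

Step 15
Reactants: 18 (Z)-2-methylbut-2-en-1-ol
Product: 19 [(2R,3S)-2,3-dimethyloxiran-2-yl]methanol
Conditions: Ti(OiPr)4 (10 mol%), D-(−)-diethyl tartrate (12 mol%), t-BuOOH (2 equiv), 4 Å molecular sieves, CH2Cl2, −20 °C
Reagents that add atoms: tert-butyl hydroperoxide, CC(C)(C)OO
Why: Sharpless asymmetric epoxidation; with the hydroxymethyl group drawn at the lower right, D-(−)-tartrate delivers oxygen to the rear face, which for this Z trisubstituted alcohol gives the (2R,3S) epoxide, and the cis relation of the C3 methyl and the hydroxymethyl group is kept.

Step 16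
Reactants: 19 [(2R,3S)-2,3-dimethyloxiran-2-yl]methanol
Product: 20 (2S,3S)-2,3-dimethyloxirane-2-carboxylic acid
Conditions: TEMPO (7 mol%), NaOCl (cat.), NaClO2 (2 equiv), MeCN/phosphate buffer (pH 6.7), 35 °C
Reagents that add atoms: sodium chlorite, [Na+].[O-]Cl=O
Why: Oxoammonium-catalysed oxidation of the primary alcohol to the aldehyde and chlorite oxidation to the acid in a buffered medium leave the epoxide and both stereocentres untouched; the descriptor at C2 changes from R to S only because the priorities change.

Step 17
Reactants: 16 3α,4α,7α,11-tetrahydroxy-5α-eudesman-8-one; 20 (2S,3S)-2,3-dimethyloxirane-2-carboxylic acid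
Product: 22 3α-[(2S,3S)-2,3-epoxy-2-methylbutanoyloxy]-4α,7α,11-trihydroxy-5α-eudesman-8-one (the target), via Yamaguchi mixed anhydride 21 (not isolated)
Conditions: 20 (1.5 equiv), 2,4,6-trichlorobenzoyl chloride (1.5 equiv), Et3N (2 equiv), THF, rt; then 16, DMAP (2 equiv), toluene, rt to 40 °C
Reagents that add atoms: none
Why: Yamaguchi esterification; the C3 hydroxyl is the only secondary one, the three tertiary hydroxyls at C4, C7 and C11 do not react with the hindered mixed anhydride under these conditions, and the amine bases are too weak to trigger retro-aldol cleavage or to open the epoxide.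

## Compound list

1 | methyl 2-hydroxy-4-methylbenzoate | COC(=O)c1ccc(C)cc1O | starting material
2 | 4-chlorobutanoyl chloride | O=C(Cl)CCCCl | starting material
3 | methyl 5-(4-chlorobutanoyl)-2-hydroxy-4-methylbenzoate | COC(=O)c1cc(C(=O)CCCCl)c(C)cc1O | intermediate
4 | methyl 5-[2-(3-chloropropyl)-1,3-dioxolan-2-yl]-2-hydroxy-4-methylbenzoate | COC(=O)c1cc(C2(CCCCl)OCCO2)c(C)cc1O | intermediate
5 | methylmagnesium bromide | C[Mg]Br | starting material
6 | 4-[2-(3-chloropropyl)-1,3-dioxolan-2-yl]-2-(2-hydroxypropan-2-yl)-5-methylphenol | CC(C)(O)c1cc(C2(CCCCl)OCCO2)c(C)cc1O | intermediate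
7 | (6S)-4-[2-(3-chloropropyl)-1,3-dioxolan-2-yl]-6-hydroxy-6-(2-hydroxypropan-2-yl)-3-methylcyclohexa-2,4-dien-1-one | CC1=CC(=O)[C@@](O)(C(C)(C)O)C=C1C1(CCCCl)OCCO1 | intermediate
8 | (5S)-9-[2-(3-chloropropyl)-1,3-dioxolan-2-yl]-2,2,4,4,8-pentamethyl-1,3-dioxaspiro[4.5]deca-7,9-dien-6-one | CC1=CC(=O)[C@]2(OC(C)(C)OC2(C)C)C=C1C1(CCCCl)OCCO1 | intermediate
9 | (5S)-9-[2-(3-iodopropyl)-1,3-dioxolan-2-yl]-2,2,4,4,8-pentamethyl-1,3-dioxaspiro[4.5]deca-7,9-dien-6-one | CC1=CC(=O)[C@]2(OC(C)(C)OC2(C)C)C=C1C1(CCCI)OCCO1 | intermediate
10 | 4,4-ethylenedioxy-7α,11-isopropylidenedioxy-15-noreudesm-5-en-8-one (10β-methyl) | C[C@]12CCCC3(OCCO3)C1=C[C@@]4(OC(C)(C)OC4(C)C)C(=O)C2 | intermediate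
11 | 7α,11-isopropylidenedioxy-15-noreudesm-5-ene-4,8-dione (10β-methyl) | C[C@]12CCCC(=O)C1=C[C@@]3(OC(C)(C)OC3(C)C)C(=O)C2 | intermediate
12 | 7α,11-isopropylidenedioxy-15-nor-5α-eudesmane-4,8-dione | C[C@]12CCCC(=O)[C@@H]1C[C@@]3(OC(C)(C)OC3(C)C)C(=O)C2 | intermediate
13 | 7α,11-isopropylidenedioxy-5α-eudesm-4(15)-en-8-one | C[C@]12CCCC(=C)[C@@H]1C[C@@]3(OC(C)(C)OC3(C)C)C(=O)C2 | intermediate
14 | 3α-hydroxy-7α,11-isopropylidenedioxy-5α-eudesm-4(15)-en-8-one | C[C@]12CC[C@@H](O)C(=C)[C@@H]1C[C@@]3(OC(C)(C)OC3(C)C)C(=O)C2 | intermediate
15 | 3α,4α-dihydroxy-7α,11-isopropylidenedioxy-5α-eudesman-8-one | C[C@]12CC[C@@H](O)[C@](O)(C)[C@@H]1C[C@@]3(OC(C)(C)OC3(C)C)C(=O)C2 | intermediate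
16 | 3α,4α,7α,11-tetrahydroxy-5α-eudesman-8-one | C[C@]12CC[C@@H](O)[C@](O)(C)[C@@H]1C[C@](O)(C(C)(C)O)C(=O)C2 | intermediate
17 | angelic acid ((Z)-2-methylbut-2-enoic acid) | C/C=C(/C)C(=O)O | starting material
18 | (Z)-2-methylbut-2-en-1-ol | C/C=C(/C)CO | intermediate
19 | [(2R,3S)-2,3-dimethyloxiran-2-yl]methanol | C[C@@H]1O[C@]1(C)CO | intermediate
20 | (2S,3S)-2,3-dimethyloxirane-2-carboxylic acid | C[C@@H]1O[C@]1(C)C(=O)O | intermediate
21 | (2S,3S)-2,3-dimethyloxirane-2-carboxylic 2,4,6-trichlorobenzoic anhydride | C[C@@H]1O[C@]1(C)C(=O)OC(=O)c1c(Cl)cc(Cl)cc1Cl | intermediate (not isolated)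
22 | (3R,4S,5R,7S,10R)-4,7,11-trihydroxy-8-oxo-5α-eudesman-3-yl (2S,3S)-2,3-dimethyloxirane-2-carboxylate | C[C@@H]1O[C@]1(C)C(=O)O[C@@H]1CC[C@]2(C)CC(=O)[C@@](O)(C(C)(C)O)C[C@H]2[C@]1(C)O | target

## Step count and uncertain steps

Total step count: 17. Longest linear sequence: 14 steps (steps 1 to 13 and step 17); steps 14 to 16 form the three-step branch to acid 20.

**Step 7 (key step, proposed new method).** The most likely failure is ring closure at the wrong carbon. The radical can add in the 6-endo mode to C6, which is a CH carbon and gives a more delocalised radical, in place of the fully substituted C10. Less likely failures are addition on the β face of C10 and reduction of the radical before it cyclises. The fallback sets out from 8 and returns at 12, using known reaction types only.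
- Exchange of the C4 dioxolane in wet acetone with PPTS gives the chloro ketone dienone F1.
- Conjugate reduction of its C4 enone with the monovalent copper hydride [(Ph3P)CuH]6 delivers hydride to C6 and saturates C5=C6, so that the competing acceptor is gone. After equilibration of the acidic C5 centre through the dienol, the epimer with the chain on the α face, the 4-acyl-3-methylcyclohexenone F2, is separated.
- NaI in acetone gives the iodide F3.
- The silane conditions of step 7 then close ring A by a 6-exo addition onto a 3-methylcyclohex-2-enone, a well-known way to an angular methyl, and give the cis-fused diketone F4.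
- DBU epimerises C5 to the trans-fused diketone 12.

In this variant the closure is cis and takes the face on which the chain sits, so C10 follows the C5 configuration. The epimer with the chain cis to O7 is the one that is needed, and it is probably not the favoured one; the other epimer has to be re-equilibrated before the closure.

**Step 4.** The enantioselectivity may be incomplete, because the substrate carries a free tertiary alcohol that can bind iodine and a para substituent that the known cases lack. The ortho-quinol may also be lost through [4+2] dimerisation or through retro-aldol loss of acetone with rearomatisation. The fallback sets out from 6 and returns at 8. Racemic hydroxylation with stabilised 2-iodoxybenzoic acid gives 7 together with its enantiomer F5. Immediate acetonide formation as in step 5 gives 8 together with its enantiomer F6, and the two are separated by chromatography on a chiral stationary phase.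

**Step 10.** The basic ylide may enolise the C4 ketone. That slows the olefination, can move C5 to the cis series before the alkene fixes it, and leaves time for attack at C8. The fallback sets out from 12 and returns at 13. The weakly basic reagent from Me3SiCH2Li and CeCl3 adds to the C4 ketone from the equatorial α side to give the β-hydroxy silane F7, and KH in THF eliminates trimethylsilanolate to give 13 (Peterson olefination).

**Step 12.** The facial selectivity of oxygen capture at the planar C4 radical may be poor, giving the 4β-hydroxy epimer, or the alkene may be reduced without hydration. The fallback sets out from 14 and returns at 15.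
- VO(acac)2 with t-BuOOH epoxidises the exocyclic alkene on the face of the allylic 3α-hydroxyl and gives the 4α,15-epoxide F8.
- LiI in AcOH/THF opens it at the primary carbon to the iodohydrin F9.
- (Me3Si)3SiH with AIBN removes the iodine and leaves the C15 methyl of 15.

**Step 17.** The axial, neopentyl-type C3 hydroxyl may react only slowly with the α-quaternary acid. Forcing conditions on the unprotected tetraol invite retro-aldol loss of acetone or acyl transfer. The fallback sets out from 15 and returns at 22. Acid 20 is coupled under the same Yamaguchi conditions, at higher temperature if needed, with 15, in which the diol is still protected, to give the ester acetonide F10. The acetonide is then removed with aqueous CF3CO2H at 0 °C, conditions that electron-poor glycidic esters are expected to survive.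

## Further compounds

F1 | step 7 | (5S)-9-(4-chlorobutanoyl)-2,2,4,4,8-pentamethyl-1,3-dioxaspiro[4.5]deca-7,9-dien-6-one | CC1=CC(=O)[C@]2(OC(C)(C)OC2(C)C)C=C1C(=O)CCCCl
F2 | step 7 | 9-(4-chlorobutanoyl)-2,2,4,4,8-pentamethyl-1,3-dioxaspiro[4.5]dec-7-en-6-one with the acyl chain cis to O1 (eudesmane 5β-H, 7S) | CC1=CC(=O)[C@]2(OC(C)(C)OC2(C)C)C[C@@H]1C(=O)CCCCl
F3 | step 7 | 9-(4-iodobutanoyl)-2,2,4,4,8-pentamethyl-1,3-dioxaspiro[4.5]dec-7-en-6-one with the acyl chain cis to O1 (eudesmane 5β-H, 7S) | CC1=CC(=O)[C@]2(OC(C)(C)OC2(C)C)C[C@@H]1C(=O)CCCI
F4 | step 7 | 7α,11-isopropylidenedioxy-15-nor-5β-eudesmane-4,8-dione (cis-fused, 10β-methyl) | C[C@]12CCCC(=O)[C@H]1C[C@@]3(OC(C)(C)OC3(C)C)C(=O)C2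
F5 | step 4 | (6R)-4-[2-(3-chloropropyl)-1,3-dioxolan-2-yl]-6-hydroxy-6-(2-hydroxypropan-2-yl)-3-methylcyclohexa-2,4-dien-1-one | CC1=CC(=O)[C@](O)(C(C)(C)O)C=C1C1(CCCCl)OCCO1
F6 | step 4 | (5R)-9-[2-(3-chloropropyl)-1,3-dioxolan-2-yl]-2,2,4,4,8-pentamethyl-1,3-dioxaspiro[4.5]deca-7,9-dien-6-one | CC1=CC(=O)[C@@]2(OC(C)(C)OC2(C)C)C=C1C1(CCCCl)OCCO1
F7 | step 10 | 4β-hydroxy-7α,11-isopropylidenedioxy-15-(trimethylsilyl)-5α-eudesman-8-one (4α-CH2SiMe3) | C[C@]12CCC[C@@](O)(C[Si](C)(C)C)[C@@H]1C[C@@]3(OC(C)(C)OC3(C)C)C(=O)C2
F8 | step 12 | 4α,15-epoxy-3α-hydroxy-7α,11-isopropylidenedioxy-5α-eudesman-8-one | C[C@]12CC[C@@H](O)[C@]3(CO3)[C@@H]1C[C@@]4(OC(C)(C)OC4(C)C)C(=O)C2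
F9 | step 12 | 3α,4α-dihydroxy-15-iodo-7α,11-isopropylidenedioxy-5α-eudesman-8-one | C[C@]12CC[C@@H](O)[C@](O)(CI)[C@@H]1C[C@@]3(OC(C)(C)OC3(C)C)C(=O)C2
F10 | step 17 | 4α-hydroxy-7α,11-isopropylidenedioxy-8-oxo-5α-eudesman-3α-yl (2S,3S)-2,3-dimethyloxirane-2-carboxylate | C[C@@H]1O[C@]1(C)C(=O)O[C@@H]1CC[C@]2(C)CC(=O)[C@]3(OC(C)(C)OC3(C)C)C[C@H]2[C@]1(C)O
A1 | alternative 1 | 11-(triethylsilyloxy)-5α-eudesm-3-en-9-one | C1=C(C)[C@@H]2C[C@H](C(C)(C)O[Si](CC)(CC)CC)CC(=O)[C@@]2(C)CC1
A2 | alternative 1 | (7E)-2,8-dimethyl-5-[2-(triethylsilyloxy)propan-2-yl]deca-1,7,9-trien-3-one (C5 of the chain configured as C7 of A1) | C=C(C)C(=O)C[C@@H](C(C)(C)O[Si](CC)(CC)CC)C/C=C(\C)C=C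
A3 | alternative 2 | 7α-hydroxy-5α-eudesma-3,11-dien-8-one | C1=C(C)[C@@H]2C[C@](O)(C(C)=C)C(=O)C[C@@]2(C)CC1
A4 | alternative 2 | 2-[1,3-dimethyl-2-(3-methyl-2-oxobut-3-enyl)cyclohex-3-en-1-yl]acetaldehyde (eudesmane 5α-H, 10β-methyl) | C1=C(C)[C@H](CC(=O)C(C)=C)[C@@](C)(CC=O)CC1
A5 | alternative 3 | 4(15)-methylene-11,12,13-trinor-5α-eudesman-8-one (10β-methyl) | C=C1CCC[C@]2(C)CC(=O)CC[C@@H]12
A6 | alternative 3 | triisopropyl{[(5E)-6-methylundeca-1,5-dien-10-yn-2-yl]oxy}silane | C#CCCC/C(C)=C/CCC(=C)O[Si](C(C)C)(C(C)C)C(C)C
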